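**Assumptions (one line each):** (i) the phosphine [3+2] gives the regioisomer with C8 bonded to C9 and C6 bonded to C5; (ii) acylation of lactol 14 gives the axial acylal matching the target at C1 (separate anomers if needed); (iii) stannane 8 is obtained from (tributylstannyl)methanol + TBSCl. Iridoid numbering is used: C1 is the acetal carbon, C10 is the CH2O on C8, and C11 is the CH2O on C4.

## Retrosynthetic overview
1. Target ⇐ bis-acylation (C1 lactol OH, C11 OH) after O-allyl and O-TBS removal from C10-acetate diol 12.
2. The trans-7,8-diol with 10-OAc ⇐ base-mediated Payne rearrangement/acetolysis of the convex-face epoxy allylic alcohol 11, which fixes C7 (epoxide oxygen retained) and C8 (inversion).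
3. Ring order: the pyran is built first (Achmatowicz dearomatisation of furfuryl alcohol), then the cis-fused cyclopentene by phosphine-catalysed [3+2] of an allenoate onto pyranone 4. The C3=C4 enol ether and C11 come last from the ring-A ketone via enol triflate and Stille coupling.

## Route

**Step 1**
Reactants: 1 furfuryl alcohol
Product: 2 6-hydroxy-2H-pyran-3(6H)-one (racemic, anomeric mixture)
Conditions: NBS, NaHCO3, NaOAc·3H2O, THF/H2O (4:1), 0 °C
Reagents that add atoms: water (O)
Why: Achmatowicz oxidative ring expansion dearomatises the furan and gives the pyran acetal oxidation level needed at C1. No stereocentre is controlled here.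

**Step 2**
Reactants: 2
Product: 3 6-(tert-butoxycarbonyloxy)-2H-pyran-3(6H)-one (anomeric mixture)
Conditions: Boc2O, DMAP (cat.), CH2Cl2, −78 °C
Reagents that add atoms: Boc2O, CC(C)(C)OC(=O)OC(=O)OC(C)(C)C
Why: The anomeric carbonate is a leaving group for Pd π-allyl/oxocarbenium chemistry.

**Step 3**
Reactants: 3
Product: 4 (6R)-6-(allyloxy)-2H-pyran-3(6H)-one
Conditions: allyl alcohol (1.5 equiv), Pd2(dba)3·CHCl3 (2.5 mol %), DACH-phenyl Trost ligand (7.5 mol %) of the appropriate handedness to give (6R)-4, CH2Cl2, 0 °C
Reagents that add atoms: allyl alcohol, C=CCO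
Why: Proposed new method: Pd-catalysed dynamic kinetic asymmetric O-allylation. Both anomers of 3 ionise to the same Pd-bound oxocarbenium/π-allyl species, which the chiral ligand captures enantioselectively. The closest known chemistry is stereospecific Pd glycosylation of Boc-pyranones plus Trost DYKAT. This sets the only stereocentre in 4, which controls the facial selectivity of step 4.

**Step 4**
Reactants: 4 and 5 ethyl buta-2,3-dienoate
Product: 6 cis-fused bicyclic ketone-enoate (1-allyloxy-4-oxo, C7=C8, CO2Et on C8)
Conditions: PBu3 (20 mol %), toluene, 40 °C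
Reagents that add atoms: none (5 is numbered)
Why: Proposed new method: Lu-type phosphine-catalysed [3+2] annulation of an allenoate onto a cyclic enone. The phosphonium zwitterion attacks C9 (β to the ketone) anti to the pseudoaxial 6-allyloxy group. The resulting enolate at C5 closes onto the vinylphosphonium, so C6 bonds to C5 and PBu3 is expelled. This forms the cis ring fusion and puts C1–O trans to the new C8–C9 bond, as in the target. It sets C5 and C9 and installs C6, C7, C8 and C10 in one step; cyclic β-substituted enones are poor Lu acceptors, so this is the riskiest bond-forming step.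

**Step 5**
Reactants: 6
Product: 7 enol triflate (C3=C4–OTf)
Conditions: KHMDS (1.1 equiv), THF, −78 °C; then PhNTf2 (1.2 equiv)
Reagents that add atoms: PhNTf2, O=S(=O)(C(F)(F)F)N(c1ccccc1)S(=O)(=O)C(F)(F)F
Why: Kinetic enolisation takes place at the O-flanked CH2 (C3), giving the enol triflate toward the acetal oxygen. C5 and C9 are untouched.

**Step 6**
Reactants: 7 and 8 tributyl[(tert-butyldimethylsilyloxy)methyl]stannane
Product: 9 enol ether with C11–OTBS
Conditions: Pd(PPh3)4 (5 mol %), LiCl (3 equiv), THF, 65 °C
Reagents that add atoms: none (8 is numbered)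
Why: Stille coupling of a vinyl triflate with an α-alkoxymethylstannane installs C11 and gives the C3=C4 enol ether with retention.

**Step 7**
Reactants: 9
Product: 10 allylic alcohol (C10–OH)
Conditions: DIBAL-H (3 equiv), CH2Cl2, −78 → 0 °C
Reagents that add atoms: none
Why: Reduction of the conjugated ester to the primary allylic alcohol. The allyl acetal, TBS ether and enol ether are inert at low temperature.

**Step 8**
Reactants: 10
Product: 11 7,8-epoxy-10-ol (epoxide on the convex face, cis to H5/H9)
Conditions: VO(acac)2 (5 mol %), TBHP (1.5 equiv), CH2Cl2, 0 °C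
Reagents that add atoms: tert-butyl hydroperoxide, CC(C)(C)OO
Why: Hydroxyl-directed (Sharpless–Mihelich) epoxidation delivers oxygen to the face anti to the ring-A substituents at C1 and C4. This places the C7–O on the convex face, as required. Vanadium is selective for the allylic alcohol over the enol ether.

**Step 9**
Reactants: 11
Product: 12 (7-OH, 8-OH, 10-OAc; C8–OH down, C10 up)
Conditions: CsOAc (3 equiv), AcOH (1 equiv), DMF, 80 °C
Reagents that add atoms: acetic acid, CC(=O)O
Why: Proposed new method: Payne rearrangement/acetolysis. The C10 alkoxide opens the C7–C8 epoxide at C8 with inversion, giving the spiro 8,10-epoxide (O down, C10 up) and a free C7–OH that keeps its up configuration. Acetate then opens the spiro epoxide at the primary C10. The net result is the trans-7,8-diol with C10–OAc, and the conditions are acid-free so the enol ether and acetal survive. The closest known chemistry is Payne rearrangement/nucleophile ring opening of 2,3-epoxy alcohols; the relief of cyclopentene-oxide strain should favour the spiro epoxide.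

**Step 10**
Reactants: 12
Product: 13 (C11–OH)
Conditions: HF·pyridine, pyridine, THF, 0 °C → rt
Reagents that add atoms: none
Why: Buffered fluoride removes the primary TBS ether without disturbing the acetate, enol ether or allyl acetal.

**Step 11**
Reactants: 13
Product: 14 lactol (C1–OH, anomeric mixture; use immediately)
Conditions: Pd(PPh3)4 (5 mol %), morpholine (5 equiv), THF, rt
Reagents that add atoms: none
Why: Pd(0)-catalysed allyl transfer cleaves the anomeric O-allyl acetal under neutral conditions, so the enol ether is spared. C1 is re-set in the next step.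

**Step 12**
Reactants: 14 and 15 isovaleryl chloride
Product: 16 target
Conditions: 15 (2.3 equiv), pyridine, DMAP (cat.), CH2Cl2, −20 → 0 °C
Reagents that add atoms: none (15 is numbered)
Why: Acylation of the two most nucleophilic OH groups (lactol C1–OH and primary C11–OH). The C7 secondary and C8 tertiary OH groups are hindered and stay free. The anomeric acylation goes to the axial acylal, matching the target.

## Compound list
1 | furfuryl alcohol | OCc1ccco1 | starting material
2 | 6-hydroxy-2H-pyran-3(6H)-one | O=C1COC(O)C=C1 | intermediate
3 | 6-(Boc-oxy)-2H-pyran-3(6H)-one | O=C1COC(OC(=O)OC(C)(C)C)C=C1 | intermediate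
4 | (6R)-6-(allyloxy)-2H-pyran-3(6H)-one | O=C1CO[C@@H](OCC=C)C=C1 | intermediate
5 | ethyl buta-2,3-dienoate | C=C=CC(=O)OCC | starting material
6 | ethyl 1-allyloxy-4-oxo-cyclopenta[c]pyran-8-carboxylate (C7=C8, cis-fused) | CCOC(=O)C1=CC[C@@H]2C(=O)CO[C@@H](OCC=C)[C@H]12 | intermediate
7 | enol triflate of 6 | CCOC(=O)C1=CC[C@@H]2C(OS(=O)(=O)C(F)(F)F)=CO[C@@H](OCC=C)[C@H]12 | intermediate
8 | tributyl[(TBS-oxy)methyl]stannane | CCCC[Sn](CCCC)(CCCC)CO[Si](C)(C)C(C)(C)C | starting material
9 | enoate with C11–OTBS, C3=C4 enol ether | CCOC(=O)C1=CC[C@@H]2C(CO[Si](C)(C)C(C)(C)C)=CO[C@@H](OCC=C)[C@H]12 | intermediate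
10 | allylic alcohol (C10–OH) | OCC1=CC[C@@H]2C(CO[Si](C)(C)C(C)(C)C)=CO[C@@H](OCC=C)[C@H]12 | intermediate
11 | 7,8-epoxy-10-ol (convex epoxide) | OC[C@]12O[C@H]1C[C@@H]3C(CO[Si](C)(C)C(C)(C)C)=CO[C@@H](OCC=C)[C@H]23 | intermediate
12 | 10-acetate, 7,8-diol, 1-O-allyl, 11-OTBS | CC(=O)OC[C@]1(O)[C@H]2[C@H](OCC=C)OC=C(CO[Si](C)(C)C(C)(C)C)[C@H]2C[C@@H]1O | intermediate
13 | 11-alcohol of 12 | CC(=O)OC[C@]1(O)[C@H]2[C@H](OCC=C)OC=C(CO)[C@H]2C[C@@H]1O | intermediate
14 | lactol (C1–OH) | CC(=O)OC[C@]1(O)[C@H]2C(O)OC=C(CO)[C@H]2C[C@@H]1O | intermediate
15 | isovaleryl chloride | CC(C)CC(=O)Cl | starting material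
16 | target | CC(=O)OC[C@]1(O)[C@H]2[C@H](OC(=O)CC(C)C)OC=C(COC(=O)CC(C)C)[C@H]2C[C@@H]1O | target

**Total steps:** 12. **Longest linear sequence:** 12 (1 → 2 → 3 → 4 → 6 → 7 → 9 → 10 → 11 → 12 → 13/14 → 16; 5, 8 and 15 enter convergently).

## Three steps most likely to fail
1. **Step 4 (phosphine [3+2] on the pyranone).** Cyclic β-substituted enones are poor Lu acceptors, and the α′-CH2 is acidic. Fallback (different approach): conjugate addition of a 2-(TBSOCH2)vinyl cuprate to 4 with allyl bromide trapping, ring-closing metathesis (Grubbs II) to the cyclopentene, and DBU epimerisation at C5 to the cis-fused ring. This gives the C10–OTBS analogue of 10 after desilylation.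
2. **Step 9 (Payne rearrangement/acetolysis).** The spiro epoxide may not form, or acetate may attack C7 instead. Fallback (different approach): install the diol before the enol ether exists. Ketalise the ketone of 6, reduce the ester, epoxidise, and hydrolyse epoxide and ketal with aqueous acid so that water attacks the tertiary C8 with inversion. Then re-enter at the enol triflate, with the C10 primary OH acetylated selectively.
3. **Step 3 (Pd DYKAT).** The enantioselectivity is unproven for Boc-pyranones. Fallback (different approach): use the racemic Pd/PPh3 glycosylation to give (±)-4, carry it through, and resolve at allylic alcohol 10 by lipase-catalysed acetylation (PS lipase, vinyl acetate).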